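**Retrosynthetic overview**

1. The last three steps only unmask functional groups: the C1 acetate is put on, both silyl groups are removed with fluoride (which also returns the ketone), and the three benzyl ethers of ring B (the phloroglucinol ring) are hydrogenolysed.
2. The strategy rests on ring A: its adjacent carbons C1 (oxygen, later the acetate), C2 (the decamethylene chain) and C3 (oxygen, later the free hydroxyl) form a 2-alkylresorcinol whose two oxygens are different. Ring A is cut into cyclobut-2-en-1-one and a 1-(triisopropylsiloxy)alkyne (bonds C1–C2, C3–C4 and C1–C6).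
3. The siloxyalkyne comes from a terminal alkyne through its lithium ynolate. The aryl ketone comes from a Weinreb amide and 2,4,6-tris(benzyloxy)phenyllithium, and the C13 alkynoic acid from 11-bromoundecanoic acid and lithium acetylide.
4. Cyclobutenone comes from 3-oxocyclobutane-1-carboxylic acid by bromodecarboxylation and dehydrobromination.
5. Order of ring formation: ring B is bought; ring A is the only ring formed, in step 8.

Key step: step 8

**Remarks on the chemistry**

- Ring A is numbered so that C1 carries the oxygen that ends as the acetate, C2 the chain and C3 the oxygen that ends as the free hydroxyl.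
- The aryl ketone cannot pass unprotected through acetylide formation: its α-CH2 is more acidic than the alkyne C–H, and its carbonyl group would be attacked by the acetylide. It is therefore carried from step 4 to step 10 as its tert-butyldimethylsilyl enol ether, which falls off in the same fluoride step that frees the ring A phenol.
- Assumption: the geometry of this enol ether is left undefined, since the double bond is removed in step 10; the SMILES strings carry no descriptor for it.

**Route**

Step 1
Reactants: 1 11-bromoundecanoic acid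
Product: 4 tridec-12-ynoic acid, via lithium 11-bromoundecanoate 2 (not isolated), via lithium tridec-12-ynoate 3 (not isolated)
Conditions: LiC≡CH·H2NCH2CH2NH2 (2.5 equiv), DMSO, 10 °C → rt; then 1 M HCl
Reagents that add atoms: lithium acetylide–ethylenediamine complex, [Li]C#C.NCCN
Why: SN2 alkylation of lithium acetylide by the primary bromide in DMSO is the standard entry to ω-alkynoic acids; the first equivalent of acetylide only forms the carboxylate, which does not interfere.

Step 2
Reactants: 4 tridec-12-ynoic acid
Product: 6 N-methoxy-N-methyltridec-12-ynamide, via acyl imidazolide 5 (not isolated)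
Conditions: CDI, CH2Cl2, rt; then MeNHOMe·HCl, rt
Reagents that add atoms: N,O-dimethylhydroxylamine hydrochloride, CNOC.Cl; 1,1'-carbonyldiimidazole, O=C(n1ccnc1)n1ccnc1 (imidazolyl group of 5 only)
Why: Weinreb amide formation by CDI activation and aminolysis of the acyl imidazolide should proceed without touching the terminal alkyne.

Step 3
Reactants: 6 N-methoxy-N-methyltridec-12-ynamide; 7 1,3,5-tris(benzyloxy)benzene
Product: 10 1-[2,4,6-tris(benzyloxy)phenyl]tridec-12-yn-1-one, via aryllithium 8 (not isolated), via dilithio tetrahedral adduct 9 (not isolated)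
Conditions: 7 (2.3 equiv), n-BuLi (2.2 equiv), TMEDA, THF, 0 °C; then 6 (1 equiv), −78 → −20 °C; 1 M HCl
Reagents that add atoms: none
Why: Directed ortho-lithiation at the ring C–H flanked by two benzyloxy groups followed by the Weinreb ketone synthesis should give the ketone, because the chelated tetrahedral adduct stops over-addition; one equivalent of aryllithium is spent on the alkyne C–H (returning recoverable 7), and at −78 °C the resulting acetylide should add to the amide far more slowly than the aryllithium.

Step 4
Reactants: 10 1-[2,4,6-tris(benzyloxy)phenyl]tridec-12-yn-1-one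
Product: 11 1-[tert-butyl(dimethyl)silyloxy]-1-[2,4,6-tris(benzyloxy)phenyl]tridec-1-en-12-yne
Conditions: TBSOTf, Et3N, CH2Cl2, 0 °C → rt
Reagents that add atoms: tert-butyldimethylsilyl trifluoromethanesulfonate, CC(C)(C)[Si](C)(C)OS(=O)(=O)C(F)(F)F
Why: Soft enolization (silyl triflate and amine) of a ketone with a single enolizable side should give the silyl enol ether and leave the alkyne C–H untouched, which removes both the acidic α-CH2 and the electrophilic carbonyl before step 5.

Step 5
Reactants: 11 1-[tert-butyl(dimethyl)silyloxy]-1-[2,4,6-tris(benzyloxy)phenyl]tridec-1-en-12-yne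
Product: 14 1-[tert-butyl(dimethyl)silyloxy]-1-[2,4,6-tris(benzyloxy)phenyl]-13-(triisopropylsilyloxy)tridec-1-en-12-yne, via lithium acetylide 12 (not isolated), via lithium ynolate 13 (not isolated)
Conditions: LiN(SiMe3)2, THF, −78 °C; t-BuOOLi (from t-BuOOH + LiN(SiMe3)2), −78 → 0 °C; TIPSOTf, −78 → 0 °C; Et3N-deactivated silica
Reagents that add atoms: tert-butyl hydroperoxide, CC(C)(C)OO; triisopropylsilyl trifluoromethanesulfonate, CC(C)[Si](C(C)C)(C(C)C)OS(=O)(=O)C(F)(F)F
Why: Oxidation of a lithium acetylide by lithium tert-butyl peroxide to the lithium ynolate and O-silylation with the bulky silyl triflate is the established synthesis of 1-siloxyalkynes from terminal alkynes, and the silyl enol ether and benzyl ethers have no site that the amide base or the peroxide anion should attack.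

Step 6
Reactants: 15 3-oxocyclobutane-1-carboxylic acid
Product: 17 3-bromocyclobutan-1-one, via acyl hypobromite 16 (not isolated)
Conditions: HgO, Br2, MgSO4, CH2Cl2, reflux
Reagents that add atoms: bromine, BrBr
Why: The Cristol–Firth variant of the Hunsdiecker reaction (radical bromodecarboxylation through the acyl hypobromite) is the known way from this acid to the β-bromo ketone.

Step 7
Reactants: 17 3-bromocyclobutan-1-one
Product: 18 cyclobut-2-en-1-one
Conditions: n-Bu3N (2 equiv), rt, reduced pressure, product collected in a −78 °C trap and kept as a cold toluene solution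
Reagents that add atoms: none
Why: E1cB-type dehydrobromination of the β-bromo ketone by a tertiary amine should give the enone, which is removed from the base by vacuum transfer before it can oligomerize.

Step 8
Reactants: 14 1-[tert-butyl(dimethyl)silyloxy]-1-[2,4,6-tris(benzyloxy)phenyl]-13-(triisopropylsilyloxy)tridec-1-en-12-yne; 18 cyclobut-2-en-1-one
Product: 23 2-{11-[tert-butyl(dimethyl)silyloxy]-11-[2,4,6-tris(benzyloxy)phenyl]undec-10-en-1-yl}-3-(triisopropylsilyloxy)phenol, via vinylketene 19 (not isolated), via vinylcyclobutenone 20 (not isolated), via dienylketene 21 (not isolated), via cyclohexadienone 22 (not isolated)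
Conditions: 18 (2.5 equiv, added in portions as a cold toluene solution), BHT (cat.), toluene, sealed tube, 80 °C; then 110 °C
Reagents that add atoms: none
Why: Heating opens cyclobutenone 18 in a four-electron electrocyclic reaction to vinylketene 19, whose ketene C=C adds to the siloxyalkyne of 14 in a [2+2] cycloaddition to give 4-vinylcyclobutenone 20 (ring A bonds C1–C2 and C3–C4); a second four-electron opening gives dienylketene 21, and six-electron electrocyclization (ring A bond C1–C6) followed by tautomerization of cyclohexadienone 22 gives the phenol. The closest known reaction type is the Danheiser benzannulation of cyclobutenones with 1-siloxyalkynes to resorcinol monosilyl ethers, applied here with the unsubstituted parent cyclobutenone. Ring A is closed by the 6π electrocyclization of the dienylketene, a pericyclic closure in which the ketene carbon C1 bonds to the terminal vinyl carbon C6; the ring openings before it are reversible, so material should funnel through the isomer of 21 that can close. No stereocenter remains, since the sp3 carbon of 20 is lost on ring opening. The step needs regioselectivity in the [2+2] event, and the oxygen-polarized alkyne secures it because its nucleophilic, chain-bearing carbon attacks the electrophilic ketene carbonyl carbon, which places the chain at C2 between the ketene-derived free hydroxyl (C1) and the silyloxy group (C3). It also needs chemoselectivity for the siloxyalkyne over the silyl enol ether, which the much higher nucleophilicity of the ynol ether and the shielding of the trisubstituted enol ether by the 2,6-bis(benzyloxy)aryl group should provide.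

Step 9
Reactants: 23 2-{11-[tert-butyl(dimethyl)silyloxy]-11-[2,4,6-tris(benzyloxy)phenyl]undec-10-en-1-yl}-3-(triisopropylsilyloxy)phenol
Product: 24 2-{11-[tert-butyl(dimethyl)silyloxy]-11-[2,4,6-tris(benzyloxy)phenyl]undec-10-en-1-yl}-3-(triisopropylsilyloxy)phenyl acetate
Conditions: Ac2O, pyridine, DMAP (cat.), CH2Cl2, 0 °C → rt
Reagents that add atoms: acetic anhydride, CC(=O)OC(C)=O
Why: DMAP-catalysed O-acylation can only reach the single free hydroxyl (C1), so the two ring A oxygens stay differentiated, and silyl ether and silyl enol ether are stable to these non-acidic, fluoride-free conditions.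

Step 10
Reactants: 24 2-{11-[tert-butyl(dimethyl)silyloxy]-11-[2,4,6-tris(benzyloxy)phenyl]undec-10-en-1-yl}-3-(triisopropylsilyloxy)phenyl acetate
Product: 25 3-hydroxy-2-{11-oxo-11-[2,4,6-tris(benzyloxy)phenyl]undecyl}phenyl acetate
Conditions: TBAF, AcOH (1:1), THF, 0 °C → rt
Reagents that add atoms: none
Why: Fluoride-induced desilylation should cleave the aryl silyl ether to the C3 phenol and the silyl enol ether to the ketone (after protonation on carbon), while the acetic acid buffer protonates the phenoxide and enolate at once and so protects the aryl acetate.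

Step 11
Reactants: 25 3-hydroxy-2-{11-oxo-11-[2,4,6-tris(benzyloxy)phenyl]undecyl}phenyl acetate
Product: 26 3-hydroxy-2-[11-oxo-11-(2,4,6-trihydroxyphenyl)undecyl]phenyl acetate (CNP0111377.0)
Conditions: H2 (1 atm), Pd/C, EtOAc, rt
Reagents that add atoms: none
Why: Catalytic hydrogenolysis should remove the three benzyl aryl ethers while the aryl acetate and the hydrogen-bonded acylphloroglucinol ketone survive, and the non-nucleophilic solvent avoids transesterification of the acetate.

**Compound list**

1 | 11-bromoundecanoic acid | OC(=O)CCCCCCCCCCBr | starting material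
2 | lithium 11-bromoundecanoate | [Li+].[O-]C(=O)CCCCCCCCCCBr | intermediate
3 | lithium tridec-12-ynoate | [Li+].[O-]C(=O)CCCCCCCCCCC#C | intermediate
4 | tridec-12-ynoic acid | OC(=O)CCCCCCCCCCC#C | intermediate
5 | 1-(1H-imidazol-1-yl)tridec-12-yn-1-one (acyl imidazolide) | O=C(CCCCCCCCCCC#C)n1ccnc1 | intermediate
6 | N-methoxy-N-methyltridec-12-ynamide | CON(C)C(=O)CCCCCCCCCCC#C | intermediate
7 | 1,3,5-tris(benzyloxy)benzene | c1ccc(COc2cc(OCc3ccccc3)cc(OCc3ccccc3)c2)cc1 | starting material
8 | 2,4,6-tris(benzyloxy)phenyllithium | [Li]c1c(OCc2ccccc2)cc(OCc2ccccc2)cc1OCc1ccccc1 | intermediate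
9 | lithium 13-lithio-1-[methoxy(methyl)amino]-1-[2,4,6-tris(benzyloxy)phenyl]tridec-12-yn-1-olate (dilithio tetrahedral adduct) | [Li]C#CCCCCCCCCCCC(O[Li])(N(C)OC)c1c(OCc2ccccc2)cc(OCc2ccccc2)cc1OCc1ccccc1 | intermediate
10 | 1-[2,4,6-tris(benzyloxy)phenyl]tridec-12-yn-1-one | C#CCCCCCCCCCCC(=O)c1c(OCc2ccccc2)cc(OCc2ccccc2)cc1OCc1ccccc1 | intermediate
11 | 1-[tert-butyl(dimethyl)silyloxy]-1-[2,4,6-tris(benzyloxy)phenyl]tridec-1-en-12-yne (enol ether geometry undefined) | C#CCCCCCCCCCC=C(O[Si](C)(C)C(C)(C)C)c1c(OCc2ccccc2)cc(OCc2ccccc2)cc1OCc1ccccc1 | intermediate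
12 | 13-lithio derivative of 11 (lithium acetylide) | [Li]C#CCCCCCCCCCC=C(O[Si](C)(C)C(C)(C)C)c1c(OCc2ccccc2)cc(OCc2ccccc2)cc1OCc1ccccc1 | intermediate
13 | lithium 13-[tert-butyl(dimethyl)silyloxy]-13-[2,4,6-tris(benzyloxy)phenyl]tridec-12-en-1-yn-1-olate (lithium ynolate) | [Li]OC#CCCCCCCCCCC=C(O[Si](C)(C)C(C)(C)C)c1c(OCc2ccccc2)cc(OCc2ccccc2)cc1OCc1ccccc1 | intermediate
14 | 1-[tert-butyl(dimethyl)silyloxy]-1-[2,4,6-tris(benzyloxy)phenyl]-13-(triisopropylsilyloxy)tridec-1-en-12-yne | CC(C)[Si](C(C)C)(C(C)C)OC#CCCCCCCCCCC=C(O[Si](C)(C)C(C)(C)C)c1c(OCc2ccccc2)cc(OCc2ccccc2)cc1OCc1ccccc1 | intermediate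
15 | 3-oxocyclobutane-1-carboxylic acid | O=C1CC(C(=O)O)C1 | starting material
16 | 3-oxocyclobutane-1-carbonyl hypobromite | O=C1CC(C(=O)OBr)C1 | intermediate
17 | 3-bromocyclobutan-1-one | O=C1CC(Br)C1 | intermediate
18 | cyclobut-2-en-1-one | O=C1CC=C1 | intermediate
19 | buta-1,3-dien-1-one (vinylketene) | C=CC=C=O | intermediate
20 | 4-ethenyl-2-{11-[tert-butyl(dimethyl)silyloxy]-11-[2,4,6-tris(benzyloxy)phenyl]undec-10-en-1-yl}-3-(triisopropylsilyloxy)cyclobut-2-en-1-one (racemic at C4) | O=C1C(C=C)C(O[Si](C(C)C)(C(C)C)C(C)C)=C1CCCCCCCCCC=C(O[Si](C)(C)C(C)(C)C)c1c(OCc2ccccc2)cc(OCc2ccccc2)cc1OCc1ccccc1 | intermediate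
21 | 2-{11-[tert-butyl(dimethyl)silyloxy]-11-[2,4,6-tris(benzyloxy)phenyl]undec-10-en-1-yl}-3-(triisopropylsilyloxy)hexa-1,3,5-trien-1-one (dienylketene; ketene carbon and vinyl group cis across C3=C4) | O=C=C(CCCCCCCCCC=C(O[Si](C)(C)C(C)(C)C)c1c(OCc2ccccc2)cc(OCc2ccccc2)cc1OCc1ccccc1)/C(O[Si](C(C)C)(C(C)C)C(C)C)=C\C=C | intermediate
22 | 2-{11-[tert-butyl(dimethyl)silyloxy]-11-[2,4,6-tris(benzyloxy)phenyl]undec-10-en-1-yl}-3-(triisopropylsilyloxy)cyclohexa-2,4-dien-1-one | O=C1CC=CC(O[Si](C(C)C)(C(C)C)C(C)C)=C1CCCCCCCCCC=C(O[Si](C)(C)C(C)(C)C)c1c(OCc2ccccc2)cc(OCc2ccccc2)cc1OCc1ccccc1 | intermediate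
23 | 2-{11-[tert-butyl(dimethyl)silyloxy]-11-[2,4,6-tris(benzyloxy)phenyl]undec-10-en-1-yl}-3-(triisopropylsilyloxy)phenol | Oc1cccc(O[Si](C(C)C)(C(C)C)C(C)C)c1CCCCCCCCCC=C(O[Si](C)(C)C(C)(C)C)c1c(OCc2ccccc2)cc(OCc2ccccc2)cc1OCc1ccccc1 | intermediate
24 | 2-{11-[tert-butyl(dimethyl)silyloxy]-11-[2,4,6-tris(benzyloxy)phenyl]undec-10-en-1-yl}-3-(triisopropylsilyloxy)phenyl acetate | CC(=O)Oc1cccc(O[Si](C(C)C)(C(C)C)C(C)C)c1CCCCCCCCCC=C(O[Si](C)(C)C(C)(C)C)c1c(OCc2ccccc2)cc(OCc2ccccc2)cc1OCc1ccccc1 | intermediate
25 | 3-hydroxy-2-{11-oxo-11-[2,4,6-tris(benzyloxy)phenyl]undecyl}phenyl acetate | CC(=O)Oc1cccc(O)c1CCCCCCCCCCC(=O)c1c(OCc2ccccc2)cc(OCc2ccccc2)cc1OCc1ccccc1 | intermediate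
26 | 3-hydroxy-2-[11-oxo-11-(2,4,6-trihydroxyphenyl)undecyl]phenyl acetate (CNP0111377.0) | CC(=O)Oc1cccc(O)c1CCCCCCCCCCC(=O)c1c(O)cc(O)cc1O | target

**Step count**

Total step count: 11. Longest linear sequence: 9 steps (steps 1–5 and 8–11); steps 6 and 7 are the side branch to cyclobutenone.

**Steps most likely to fail**

1. Step 8 (benzannulation). Oligomerization or evaporative loss of the unsubstituted cyclobutenone, and dimerization of the vinylketene, may outrun capture by the siloxyalkyne. The phenol formed may also be acylated by surplus vinylketene.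
Fallback: it sets out from 14 and comes back to the route at 20, then 23. Vinylketene 19 is generated without any cyclobutenone, by 1,4-dehydrochlorination of (E)-but-2-enoyl chloride with Et3N. The acid chloride is added slowly to 14 and Et3N in CH2Cl2 at 0 °C → rt, so that the ketene stays at low stationary concentration and the [2+2] adduct 20 forms at low temperature. After removal of the ammonium salt and change of solvent, 20 is heated in toluene (80–110 °C) and passes through 21 and 22 to 23. This fallback makes no compound outside the compound list (F0).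

2. Step 5 (siloxyalkyne formation). The enol ether may be desilylated by the peroxide anion or by silyl transfer to the ynolate. The acetylide may be oxidized incompletely, or the acid-sensitive siloxyalkyne may be lost on purification.
Fallback: it sets out from aryllithium 8 and comes back to the route at the target 26, without any siloxyalkyne. Ring A is taken from 2-iodoresorcinol and joined to the chain by Sonogashira coupling.
- Undec-10-ynoic acid is activated with CDI to 1-(1H-imidazol-1-yl)undec-10-yn-1-one F1 and converted with MeNHOMe·HCl into N-methoxy-N-methylundec-10-ynamide F2.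
- Addition of F2 to 8 (2.2 equiv, THF, −78 °C) gives, through the dilithio tetrahedral adduct F3, 1-[2,4,6-tris(benzyloxy)phenyl]undec-10-yn-1-one F4.
- 2-Iodoresorcinol is monobenzylated (BnBr, K2CO3, acetone) to 3-(benzyloxy)-2-iodophenol F5 and acetylated (Ac2O, pyridine) to 3-(benzyloxy)-2-iodophenyl acetate F6.
- Sonogashira coupling of F4 with F6 (Pd(PPh3)2Cl2, CuI, Et3N, DMF, 50 °C) gives 3-(benzyloxy)-2-{11-oxo-11-[2,4,6-tris(benzyloxy)phenyl]undec-1-yn-1-yl}phenyl acetate F7.
- Hydrogen over Pd/C in EtOAc then saturates the alkyne and cleaves all four benzyl ethers in one operation to give 26.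

3. Step 3 (aryl ketone). The hindered aryllithium may act as a base only, so that the lithium acetylide of 6 adds to a second molecule of amide. Metalation of a benzylic CH2 of 7 followed by [1,2]-Wittig rearrangement may compete with ring lithiation.
Fallback: it sets out from acid 4 and arene 7 and comes back to the route at 10, with no organolithium. Trifluoroacetic anhydride (CH2Cl2, 0 °C → rt) converts 4 into tridec-12-ynoic trifluoroacetic anhydride F8. F8 acylates the electron-rich arene 7 in a Friedel–Crafts acylation (its three free ring positions are equivalent) and gives 10 directly, so that step 2 is not needed.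

**Further compounds**

F0 | step 8 | none | none
F1 | step 5 | 1-(1H-imidazol-1-yl)undec-10-yn-1-one | O=C(CCCCCCCCC#C)n1ccnc1
F2 | step 5 | N-methoxy-N-methylundec-10-ynamide | CON(C)C(=O)CCCCCCCCC#C
F3 | step 5 | lithium 11-lithio-1-[methoxy(methyl)amino]-1-[2,4,6-tris(benzyloxy)phenyl]undec-10-yn-1-olate (dilithio tetrahedral adduct) | [Li]C#CCCCCCCCCC(O[Li])(N(C)OC)c1c(OCc2ccccc2)cc(OCc2ccccc2)cc1OCc1ccccc1
F4 | step 5 | 1-[2,4,6-tris(benzyloxy)phenyl]undec-10-yn-1-one | C#CCCCCCCCCC(=O)c1c(OCc2ccccc2)cc(OCc2ccccc2)cc1OCc1ccccc1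
F5 | step 5 | 3-(benzyloxy)-2-iodophenol | Oc1cccc(OCc2ccccc2)c1I
F6 | step 5 | 3-(benzyloxy)-2-iodophenyl acetate | CC(=O)Oc1cccc(OCc2ccccc2)c1I
F7 | step 5 | 3-(benzyloxy)-2-{11-oxo-11-[2,4,6-tris(benzyloxy)phenyl]undec-1-yn-1-yl}phenyl acetate | CC(=O)Oc1cccc(OCc2ccccc2)c1C#CCCCCCCCCC(=O)c1c(OCc2ccccc2)cc(OCc2ccccc2)cc1OCc1ccccc1
F8 | step 3 | tridec-12-ynoic trifluoroacetic anhydride | C#CCCCCCCCCCCC(=O)OC(=O)C(F)(F)F
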